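## Analysis of the target

The target 22 is a 2,4,6-trisubstituted tetrahydropyran (ring atoms O1, C2, C3, C4, C5, C6). C2 carries a 4-hydroxy-3-methoxyphenyl group, C4 a hydroxyl, and C6 a two-carbon arm C1'(OH)–C2'H2 that ends in a 4-hydroxyphenyl ring. There are four stereocentres: C2 (S), C4 (R), C6 (S) and C1' (R). Across O1 the aryl group and the side chain are trans; the C4 hydroxyl is cis to the side chain and trans to the aryl group; the C1' hydroxyl is anti (erythro) to O1 on C6. The 2,6-trans ring is the less stable diastereomer, because one of the two large groups must be axial. Every closure that can equilibrate (oxa-Michael addition, Prins cyclisation, oxocarbenium reduction) therefore drifts to the cis isomer, and the trans relationship has to be made under kinetic, stereospecific control. The C2–O1 bond is a para-oxygenated benzylic ether: acid can ionise it, base can open it through a quinone methide once the phenol is free, and hydrogenolysis can cleave it. The two phenols must be masked, and a carbonyl at C1' makes C6 epimerisable. The strategy rests on the segment O1–C6(C1')–C5–C4: C6 is an ether carbon bearing a carboxyl-level carbon (C1') and a methylene (C5), which is the pattern left by a glycolate ester-enolate Claisen rearrangement. The same oxygen O1 is bonded to the benzylic carbon C2, so a stereocentre at C2 can be relayed to C6 through a cyclic [3,3] shift that also leaves a C3=C4 double bond where the C4 oxygen is needed.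

## Retrosynthetic reasoning

**22 ⇒ 21 ⇒ 20 (protecting groups).** The last bonds cut are O–protecting-group bonds: the phenols are carried as benzyl ethers (21) and the C4 hydroxyl as a silyl ether (20). The silyl group is removed first, while the phenols are still capped, because a free para-phenol at C2 in basic fluoride could open the ring through a quinone methide and return the cis isomer. Neutral hydrogenolysis is kept for the very end.

**20 ⇒ 19 (C1'–H).** C1' is taken back to a ketone. The ring oxygen O1 is α to that carbonyl, so a chelating metal hydride can hold O1 and C=O in a five-membered chelate and deliver hydride from the face of C6–H. This gives the anti arrangement of O1 and the C1' hydroxyl, which is the (1'R) configuration. The fourth stereocentre is thus bought from the third without a chiral reagent.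

**19 ⇒ 16 + 17 (C1'–C2').** The bond between the carbonyl and the benzylic methylene is cut. The ring half becomes the N-methoxy-N-methylamide 16; the arm becomes benzylic chloride 17, used as its magnesium derivative 18. Cutting here and not at C6–C1' keeps a carboxyl-level carbon on C6, which is what the key step delivers, and removes the whole second arene as a simple halide. The forward reaction must stop at the ketone; hence the amide, which holds the tetrahedral adduct until work-up, and the silyl ether on C4, since a free alkoxide there would close back onto the carbonyl.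

**16 ⇒ 15 ⇒ 14 (amide C–N, O–Si).** The amide is traced to bridged lactone 14. The lactone is both the activated form of the C6 carboxyl and the masked form of the C4 hydroxyl, so one aminolysis releases both (15); silylation follows.

**14 ⇒ 13 ⇒ 12 (C4–O).** In acid 12 the C3=C4 double bond is γ,δ to the carboxyl on C6. Halolactonisation closes a five-membered lactone by attack at C4, and because the carboxyl is tethered to C6 the new C4–O bond can only form on the ring face that carries the carboxyl. That is the cis relationship between the C4 oxygen and the C6 substituent that the target demands. The halogen that lands on C3 (13) is removed reductively. No other way of oxidising C4 (hydroboration, epoxidation) would receive both regio- and facial control from the substrate.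

**12 ⇒ 9 (C5–C6, the key disconnection).** The C5–C6 bond is cut and the bond between the carboxyl oxygen and C3 is restored. The dihydropyran acid becomes the six-membered lactone 9, a 1,4-dioxan-2-one in which the ether oxygen is O1, the aryl-bearing carbon is C2, the vinyl-bearing carbon is C3, and the lactone methylene is the future C6. Forward, the silyl ketene acetal 10 of this lactone rearranges in a [3,3] sense to silyl ester 11 and then 12. The cut is made here because it is the only one that turns the hard 2,6-trans problem into an easy one, the cis arrangement of two adjacent substituents on a dioxanone. The forward step must transfer chirality from C3 (lost) to C6 (gained) with C2 as a bystander.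

**9 ⇒ 7 ⇒ 5 + 6 (lactone C–O, ether O–CH2).** The two-carbon glycolate unit comes from diazo ester 6, inserted into the free benzylic O–H of 5 under neutral conditions so that the benzoate stays on the allylic oxygen (7). Removal of the benzoate (8) and lactonisation give 9. The two secondary hydroxyls of the diol must be told apart, and 5 arrives with that differentiation built in.

**5 ⇒ 3 + 4, 3 ⇒ 1 + 2 (C–C between the carbinol carbons).** Aldehyde 4 is joined to the oxygen-substituted allyl donor 3 in one catalytic step that sets both stereocentres anti and leaves only the benzylic hydroxyl free. Donor 3 is the acylal of 1 with 2. All later stereocentres descend from this step.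

## Alternatives that were turned down

**Alternative 1:** The ring is cut at O1–C2 with C2 raised to a ketone. The open-chain aryl ketone diol A2 is closed under acid to the bridged ketal A1, a 6,8-dioxabicyclo[3.2.1]octane in which C2 is bonded to both O1 and the C1' oxygen. A coordinating aluminium hydride (i-Bu2AlH) is then meant to cleave the C2–O1' bond and deliver hydride from the face of the departing oxygen, leaving the aryl group trans to C6.
- For: ketalisation is thermodynamically driven and needs no selectivity; C4, C6 and C1' are set on an acyclic chain; the aryl ketone is a convenient coupling site, so the route is convergent. On convergence it is stronger than the chosen route.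
- Against: retention depends on a tight, internally delivered hydride. Here the ketal carbon bears a para-oxygenated aryl group, so C–O cleavage gives an unusually long-lived oxocarbenium ion, and external axial attack on that ion gives the 2,6-cis ring. Aluminium can also bind O1 and open the ketal to a tetrahydrofuran. The C6/C1' diol of A2 is erythro and so is not available from an (E)-alkene by asymmetric dihydroxylation.
- Comparison: the chosen strategy offers a trans relationship fixed by a concerted suprafacial shift, with no cation at C2 at any stage.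

**Alternative 2:** O1–C6 is cut. In epoxy alcohol A4 the benzylic C2 hydroxyl opens a trans epoxide spanning C6 and C1' at the nearer carbon (6-exo-tet) with inversion, giving A3, which is the same compound as 20 of the chosen route.
- For: the closure is a stereospecific SN2 reaction, so the trans ring is dictated by the configurations of C2 and C6 and not by ring thermodynamics. The C1' carbinol comes from the epoxide with the correct erythro relationship, so no chelation-controlled reduction is needed; on this point it is stronger than the chosen route. The step count to 20 is similar.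
- Against: C2, C4 and the epoxide must be installed by separate reagent-controlled operations on a flexible chain, with the C2 and C4 hydroxyls differentiated. Closure to a trans ring needs a chair with one axial group and so is slow; it competes with 7-endo opening at C1' and, under the acid normally used, with ionisation of the electron-rich benzylic carbinol (loss of the C2 configuration, elimination).
- Comparison: the chosen strategy derives all four stereocentres from one catalytic C–C bond formation and never exposes a free benzylic carbinol to acid.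

**Alternative 3:** C2–C3 and O1–C6 are cut in one cycloaddition. Aldehyde 4 and silyloxydiene A6 combine under Ti(OiPr)4–BINOL catalysis to give dihydropyranone A5 with C2 set. Axial conjugate addition of a vinyl cuprate would give the 2,6-trans ketone A7, a bulky hydride would give the axial C4 alcohol, and the vinyl group would then be turned into the C1' carbinol with its benzyl arm.
- For: the ring is reached in one step from 4 with C2 set catalytically; axial cuprate addition and equatorial hydride attack are dependable. On ring construction it is clearly shorter than the chosen route.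
- Against: aldehyde 4 is deactivated by two donor oxygens, so the Lewis-acid-catalysed cycloaddition is slow and its selectivity is at risk. A5 and A7 are β-alkoxy ketones with an electron-rich benzylic C2–O1 bond, so retro-oxa-Michael opening and re-closure can erode both the C2 configuration and the trans relationship (the cis ketone is the thermodynamic isomer). C1' would have to be created on a monosubstituted alkene beside C6 under reagent control, followed by epoxide formation and aryl-cuprate opening; several steps with C1' as the weak point.
- Comparison: the chosen route is longer to the ring, but its trans ring never carries a C4 ketone and its C1' centre is set by chelation to the ring oxygen.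

Key step: step 5

Remark on atom labels: O1, C2–C6, C1' and C2' are those of the target and are used for every ring intermediate.

Assumption: the (S) antipode of SEGPHOS is taken to direct the allyl unit to the Si face of aldehyde 4; if the sense is the reverse, (R)-SEGPHOS is used and nothing else changes.

## Route

Step 1
Reactants: 1 acrolein; 2 benzoic anhydride
Product: 3 prop-2-ene-1,1-diyl dibenzoate
Conditions: H2SO4 (cat.), CH2Cl2, 0 °C → rt
Reagents that add atoms: none
Why: Acid-catalysed acylal formation: the activated aldehyde carbon takes up both benzoate groups of the anhydride with no by-product; low temperature and a trace of acid keep 1,2-addition ahead of conjugate addition and polymerisation.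

Step 2
Reactants: 3 prop-2-ene-1,1-diyl dibenzoate; 4 4-(benzyloxy)-3-methoxybenzaldehyde
Product: 5 (1R,2S)-1-[4-(benzyloxy)-3-methoxyphenyl]-1-hydroxybut-3-en-2-yl benzoate
Conditions: [Ir(cod)Cl]2 (2.5 mol %), (S)-SEGPHOS (5 mol %), 4-chloro-3-nitrobenzoic acid (10 mol %), Cs2CO3 (20 mol %), i-PrOH (2 equiv), THF, 90 °C (sealed tube)
Reagents that add atoms: none
Why: Iridium-catalysed transfer-hydrogenative carbonyl allylation (anti-(benzoyloxy)allylation): the low-valent cyclometallated iridium benzoate complex ionises 3 to a 1-(benzoyloxy)allyl iridium species that adds to 4 through a closed chair (Zimmerman–Traxler) transition state while i-PrOH regenerates the catalyst. The anti relationship follows from the (E) geometry of the σ-allyl, the absolute sense from the bisphosphine, and the adduct carries its only free hydroxyl on the benzylic carbon.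

Step 3
Reactants: 5 (1R,2S)-1-[4-(benzyloxy)-3-methoxyphenyl]-1-hydroxybut-3-en-2-yl benzoate; 6 ethyl diazoacetate
Product: 7 ethyl 2-{[(1R,2S)-2-(benzoyloxy)-1-[4-(benzyloxy)-3-methoxyphenyl]but-3-en-1-yl]oxy}acetate
Conditions: Rh2(OAc)4 (1 mol %), CH2Cl2, rt, slow addition of 6
Reagents that add atoms: none
Why: Rhodium carbenoid O–H insertion (oxonium ylide, then proton shift) forms the ether under neutral conditions, so the benzoate cannot migrate and no stereocentre is touched; insertion into the hydroxyl is expected to outrun cyclopropanation of the electron-poor monosubstituted alkene when the diazo ester is kept dilute.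

Step 4
Reactants: 7 ethyl 2-{[(1R,2S)-2-(benzoyloxy)-1-[4-(benzyloxy)-3-methoxyphenyl]but-3-en-1-yl]oxy}acetate
Product: 9 (5R,6S)-5-[4-(benzyloxy)-3-methoxyphenyl]-6-ethenyl-1,4-dioxan-2-one, via hydroxy methyl ester 8 (not isolated)
Conditions: K2CO3 (cat.), MeOH, 0 °C → rt; AcOH quench, evaporate; PPTS (cat.), 4 Å MS, toluene, 70 °C
Reagents that add atoms: none
Why: Base-catalysed transesterification removes the benzoate as its methyl ester and exchanges the ethyl ester, then lactonisation (6-exo-trig) of the freed allylic hydroxyl is driven by removal of methanol under an acid mild enough not to ionise the benzylic ether. No stereocentre is touched, so the anti diol becomes the cis-5,6-disubstituted dioxanone.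

Step 5
Reactants: 9 (5R,6S)-5-[4-(benzyloxy)-3-methoxyphenyl]-6-ethenyl-1,4-dioxan-2-one
Product: 12 (2S,6S)-6-[4-(benzyloxy)-3-methoxyphenyl]-3,6-dihydro-2H-pyran-2-carboxylic acid, via silyl ketene acetal 10 (not isolated), via trimethylsilyl ester 11 (not isolated)
Conditions: Me3SiCl, Et3N, THF, −78 °C; LiN(SiMe3)2, −78 °C → rt, then 50 °C; aq. citric acid work-up (crude acid used directly)
Reagents that add atoms: none
Why: Deprotonation of 9 at its only enolisable position in the presence of Me3SiCl gives the cyclic O-silyl ketene acetal 10, in which the ketene acetal, the ester oxygen, the allylic carbon and the vinyl group make up the 1,5-diene of an Ireland–Claisen rearrangement. On warming, the ketene acetal carbon bonds to the vinyl terminus (the C5–C6 bond) while the allylic C–O bond of the former lactone breaks, so the dioxanone is transposed into the dihydropyran and the carboxyl leaves the ring as silyl ester 11, hydrolysed on work-up. The closest known reaction type is the ester-enolate Claisen rearrangement of 6-alkenyl-1,4-dioxan-2-ones to 3,6-dihydro-2H-pyran-2-carboxylic acids. The new ring (O1, C2, C3, C4, C5, C6) closes by suprafacial C–C bond formation in a concerted [3,3] shift; the two tether atoms O1 and C2 force a boat, bicyclo[2.2.2]octane-like transition state, and a chair is out of reach. The one new stereocentre, C6, is controlled by the allylic stereocentre that is consumed: the vinyl group must be axial and can reach the ketene acetal only from its own face. Because the aryl group at C2 is cis to the vinyl group in 9 and C2 is a bystander, the carboxyl ends up trans to the aryl group, which is the 2,6-trans relationship of the target in the (2S,6S) series. The step needs complete chirality transfer and an enolate that is trapped before it can condense; the ring-locked geometry secures the first, the silyl chloride already present secures the second, and in the cis isomer the aryl group is equatorial when the vinyl group is axial, so nothing opposes the reactive conformer. The C3=C4 double bond that results is necessarily cis and lies γ,δ to the carboxyl.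

Step 6
Reactants: 12 (2S,6S)-6-[4-(benzyloxy)-3-methoxyphenyl]-3,6-dihydro-2H-pyran-2-carboxylic acid
Product: 13 (1S,3R,4R,5S)-3-[4-(benzyloxy)-3-methoxyphenyl]-4-iodo-2,6-dioxabicyclo[3.2.1]octan-7-one
Conditions: I2, NaHCO3, MeCN, 0 °C, dark
Reagents that add atoms: iodine, II
Why: Kinetic iodolactonisation: the carboxylate on C6 opens the iodonium ion at C4 (5-exo closure to the γ-lactone, also the carbon farther from the inductively withdrawing O1), so the C4–O bond forms on the carboxyl face and iodine ends up anti on C3. This sets C4 cis to the C6 substituent, and the bicarbonate buffer protects the benzylic, allylic C2–O1 bond.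

Step 7
Reactants: 13 (1S,3R,4R,5S)-3-[4-(benzyloxy)-3-methoxyphenyl]-4-iodo-2,6-dioxabicyclo[3.2.1]octan-7-one
Product: 14 (1S,3S,5R)-3-[4-(benzyloxy)-3-methoxyphenyl]-2,6-dioxabicyclo[3.2.1]octan-7-one
Conditions: Bu3SnH, AIBN (cat.), toluene, 80 °C
Reagents that add atoms: none
Why: Radical chain dehalogenation; the secondary C3 radical is quenched by the tin hydride faster than aryl migration or acyloxy shift can occur at a normal hydride concentration, and no stereocentre other than the iodine-bearing carbon is involved.

Step 8
Reactants: 14 (1S,3S,5R)-3-[4-(benzyloxy)-3-methoxyphenyl]-2,6-dioxabicyclo[3.2.1]octan-7-one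
Product: 15 (2S,4R,6S)-6-[4-(benzyloxy)-3-methoxyphenyl]-4-hydroxy-N-methoxy-N-methyloxane-2-carboxamide
Conditions: MeNH(OMe)·HCl, AlMe3, CH2Cl2, 0 °C → rt; aq. KNaC4H4O6 work-up
Reagents that add atoms: N,O-dimethylhydroxylamine hydrochloride, CNOC.Cl
Why: Aluminium amide aminolysis of a lactone (Weinreb amide formation) cleaves the acyl–oxygen bond, so the C4 configuration is retained and the strained bridged lactone opens readily; the weakly basic aluminium amide does not epimerise C6.

Step 9
Reactants: 15 (2S,4R,6S)-6-[4-(benzyloxy)-3-methoxyphenyl]-4-hydroxy-N-methoxy-N-methyloxane-2-carboxamide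
Product: 16 (2S,4R,6S)-6-[4-(benzyloxy)-3-methoxyphenyl]-4-[(tert-butyldimethylsilyl)oxy]-N-methoxy-N-methyloxane-2-carboxamide
Conditions: TBSOTf, 2,6-lutidine, CH2Cl2, −78 → 0 °C
Reagents that add atoms: tert-butyldimethylsilyl trifluoromethanesulfonate, CC(C)(C)[Si](C)(C)OS(=O)(=O)C(F)(F)F
Why: Silyl triflate silylation is fast enough at low temperature for the hindered secondary hydroxyl and is carried out at once so that the hydroxy amide cannot close back to the lactone; the silyl ether is also a poor ligand and will not disturb the later chelation.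

Step 10
Reactants: 16 (2S,4R,6S)-6-[4-(benzyloxy)-3-methoxyphenyl]-4-[(tert-butyldimethylsilyl)oxy]-N-methoxy-N-methyloxane-2-carboxamide; 17 1-(benzyloxy)-4-(chloromethyl)benzene
Product: 19 1-[(2S,4R,6S)-6-[4-(benzyloxy)-3-methoxyphenyl]-4-[(tert-butyldimethylsilyl)oxy]oxan-2-yl]-2-[4-(benzyloxy)phenyl]ethan-1-one, via benzylic Grignard reagent 18 (not isolated)
Conditions: 17, Mg, Et2O, 0 °C (slow addition); then 16, THF, −20 → 0 °C; aq. NH4Cl
Reagents that add atoms: none
Why: Grignard addition to a Weinreb amide (Weinreb ketone synthesis): the magnesium-chelated tetrahedral adduct survives until the cold, buffered quench, so a second addition and base-mediated epimerisation at C6 are both avoided; the ketone is taken on without delay.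

Step 11
Reactants: 19 1-[(2S,4R,6S)-6-[4-(benzyloxy)-3-methoxyphenyl]-4-[(tert-butyldimethylsilyl)oxy]oxan-2-yl]-2-[4-(benzyloxy)phenyl]ethan-1-one
Product: 20 (1R)-1-[(2S,4R,6S)-6-[4-(benzyloxy)-3-methoxyphenyl]-4-[(tert-butyldimethylsilyl)oxy]oxan-2-yl]-2-[4-(benzyloxy)phenyl]ethan-1-ol
Conditions: Zn(BH4)2 (made in the flask from ZnCl2 and NaBH4 in Et2O), Et2O, −30 → 0 °C; aq. NH4Cl
Reagents that add atoms: none
Why: Chelation-controlled (Cram chelate) reduction: zinc bridges O1 and the carbonyl oxygen, and hydride enters from the face of C6–H, away from C5, giving the anti arrangement of O1 and the new hydroxyl, which is (1'R). The reagent is neutral, so the acidic α-positions of the benzyl ketone are not disturbed.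

Step 12
Reactants: 20 (1R)-1-[(2S,4R,6S)-6-[4-(benzyloxy)-3-methoxyphenyl]-4-[(tert-butyldimethylsilyl)oxy]oxan-2-yl]-2-[4-(benzyloxy)phenyl]ethan-1-ol
Product: 21 (2S,4R,6S)-2-[4-(benzyloxy)-3-methoxyphenyl]-6-{(1R)-2-[4-(benzyloxy)phenyl]-1-hydroxyethyl}oxan-4-ol
Conditions: Bu4NF, THF, 0 °C → rt
Reagents that add atoms: none
Why: Fluoride desilylation; with both phenols still benzylated the basic fluoride cannot open the ring through a quinone methide, so C2 is safe.

Step 13
Reactants: 21 (2S,4R,6S)-2-[4-(benzyloxy)-3-methoxyphenyl]-6-{(1R)-2-[4-(benzyloxy)phenyl]-1-hydroxyethyl}oxan-4-ol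
Product: 22 (2S,4R,6S)-2-(4-hydroxy-3-methoxyphenyl)-6-[(1R)-1-hydroxy-2-(4-hydroxyphenyl)ethyl]oxan-4-ol
Conditions: H2 (1 atm), 10% Pd/C, EtOAc, rt, stopped after uptake of 2 equiv
Reagents that add atoms: none
Why: Catalytic hydrogenolysis of the two aryl benzyl ethers, which are cleaved far faster than the hindered secondary benzylic C2–O1 ring ether; the neutral, aprotic medium avoids acid-promoted ionisation of the product at C2.

## Compound list

1 | acrolein (prop-2-enal) | C=CC=O | starting material
2 | benzoic anhydride | O=C(OC(=O)c1ccccc1)c1ccccc1 | starting material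
3 | prop-2-ene-1,1-diyl dibenzoate | C=CC(OC(=O)c1ccccc1)OC(=O)c1ccccc1 | intermediate
4 | 4-(benzyloxy)-3-methoxybenzaldehyde (O-benzylvanillin) | COc1cc(C=O)ccc1OCc1ccccc1 | starting material
5 | (1R,2S)-1-[4-(benzyloxy)-3-methoxyphenyl]-1-hydroxybut-3-en-2-yl benzoate | COc1cc([C@@H](O)[C@@H](OC(=O)c2ccccc2)C=C)ccc1OCc1ccccc1 | intermediate
6 | ethyl diazoacetate | CCOC(=O)C=[N+]=[N-] | starting material
7 | ethyl 2-{[(1R,2S)-2-(benzoyloxy)-1-[4-(benzyloxy)-3-methoxyphenyl]but-3-en-1-yl]oxy}acetate | COc1cc([C@@H](OCC(=O)OCC)[C@@H](OC(=O)c2ccccc2)C=C)ccc1OCc1ccccc1 | intermediate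
8 | methyl 2-{[(1R,2S)-1-[4-(benzyloxy)-3-methoxyphenyl]-2-hydroxybut-3-en-1-yl]oxy}acetate | COc1cc([C@@H](OCC(=O)OC)[C@@H](O)C=C)ccc1OCc1ccccc1 | intermediate (not isolated)
9 | (5R,6S)-5-[4-(benzyloxy)-3-methoxyphenyl]-6-ethenyl-1,4-dioxan-2-one | COc1cc([C@H]2OCC(=O)O[C@H]2C=C)ccc1OCc1ccccc1 | intermediate
10 | (2R,3S)-2-[4-(benzyloxy)-3-methoxyphenyl]-3-ethenyl-5-[(trimethylsilyl)oxy]-2,3-dihydro-1,4-dioxine | COc1cc([C@H]2OC=C(O[Si](C)(C)C)O[C@H]2C=C)ccc1OCc1ccccc1 | intermediate (not isolated)
11 | trimethylsilyl (2S,6S)-6-[4-(benzyloxy)-3-methoxyphenyl]-3,6-dihydro-2H-pyran-2-carboxylate | COc1cc([C@@H]2C=CC[C@@H](C(=O)O[Si](C)(C)C)O2)ccc1OCc1ccccc1 | intermediate (not isolated)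
12 | (2S,6S)-6-[4-(benzyloxy)-3-methoxyphenyl]-3,6-dihydro-2H-pyran-2-carboxylic acid | COc1cc([C@@H]2C=CC[C@@H](C(=O)O)O2)ccc1OCc1ccccc1 | intermediate
13 | (1S,3R,4R,5S)-3-[4-(benzyloxy)-3-methoxyphenyl]-4-iodo-2,6-dioxabicyclo[3.2.1]octan-7-one | COc1cc([C@@H]2[C@H](I)[C@@H]3C[C@@H](C(=O)O3)O2)ccc1OCc1ccccc1 | intermediate
14 | (1S,3S,5R)-3-[4-(benzyloxy)-3-methoxyphenyl]-2,6-dioxabicyclo[3.2.1]octan-7-one | COc1cc([C@@H]2C[C@@H]3C[C@@H](C(=O)O3)O2)ccc1OCc1ccccc1 | intermediate
15 | (2S,4R,6S)-6-[4-(benzyloxy)-3-methoxyphenyl]-4-hydroxy-N-methoxy-N-methyloxane-2-carboxamide | COc1cc([C@@H]2C[C@@H](O)C[C@@H](C(=O)N(C)OC)O2)ccc1OCc1ccccc1 | intermediate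
16 | (2S,4R,6S)-6-[4-(benzyloxy)-3-methoxyphenyl]-4-[(tert-butyldimethylsilyl)oxy]-N-methoxy-N-methyloxane-2-carboxamide | COc1cc([C@@H]2C[C@@H](O[Si](C)(C)C(C)(C)C)C[C@@H](C(=O)N(C)OC)O2)ccc1OCc1ccccc1 | intermediate
17 | 1-(benzyloxy)-4-(chloromethyl)benzene (4-benzyloxybenzyl chloride) | ClCc1ccc(OCc2ccccc2)cc1 | starting material
18 | [4-(benzyloxy)benzyl]magnesium chloride | Cl[Mg]Cc1ccc(OCc2ccccc2)cc1 | intermediate (not isolated)
19 | 1-[(2S,4R,6S)-6-[4-(benzyloxy)-3-methoxyphenyl]-4-[(tert-butyldimethylsilyl)oxy]oxan-2-yl]-2-[4-(benzyloxy)phenyl]ethan-1-one | COc1cc([C@@H]2C[C@@H](O[Si](C)(C)C(C)(C)C)C[C@@H](C(=O)Cc3ccc(OCc4ccccc4)cc3)O2)ccc1OCc1ccccc1 | intermediate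
20 | (1R)-1-[(2S,4R,6S)-6-[4-(benzyloxy)-3-methoxyphenyl]-4-[(tert-butyldimethylsilyl)oxy]oxan-2-yl]-2-[4-(benzyloxy)phenyl]ethan-1-ol | COc1cc([C@@H]2C[C@@H](O[Si](C)(C)C(C)(C)C)C[C@@H]([C@H](O)Cc3ccc(OCc4ccccc4)cc3)O2)ccc1OCc1ccccc1 | intermediate
21 | (2S,4R,6S)-2-[4-(benzyloxy)-3-methoxyphenyl]-6-{(1R)-2-[4-(benzyloxy)phenyl]-1-hydroxyethyl}oxan-4-ol | COc1cc([C@@H]2C[C@@H](O)C[C@@H]([C@H](O)Cc3ccc(OCc4ccccc4)cc3)O2)ccc1OCc1ccccc1 | intermediate
22 | (2S,4R,6S)-2-(4-hydroxy-3-methoxyphenyl)-6-[(1R)-1-hydroxy-2-(4-hydroxyphenyl)ethyl]oxan-4-ol | COc1cc([C@@H]2C[C@@H](O)C[C@@H]([C@H](O)Cc3ccc(O)cc3)O2)ccc1O | target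

## Step count and least certain steps

Total step count: 13. Longest linear sequence: 13 steps (1 to 22); aldehyde 4, diazo ester 6 and chloride 17 enter along the line.

**Step 5 (key step).** The rearrangement itself is geometrically assured. The likely failures are an enolate that is not silylated at once and then acylates a second lactone molecule, and ionisation of the electron-rich benzylic C2–O1 bond (allylic as well in acid 12) during warming or work-up, which would erode the C2 configuration.
Fallback, with the same acid built by ring-closing metathesis and the two ring stereocentres set independently; it sets out from 4 and returns at 12. Addition of vinylmagnesium bromide to 4 gives the racemic aryl vinyl carbinol F1, and a Sharpless kinetic resolution (Ti(OiPr)4, the diisopropyl tartrate antipode that consumes the (R)-alcohol, t-BuOOH) leaves the (S)-carbinol F2. O-Alkylation of its sodium alkoxide with bromoacetic acid gives the glycolic acid ether F3. Its mixed pivalic anhydride acylates lithiated (4R)-4-benzyl-1,3-oxazolidin-2-one to give the N-glycolyl oxazolidinone F4. Evans alkylation of the sodium enolate (NaN(SiMe3)2, allyl iodide, −78 °C) sets C6 and gives the pent-4-enoyl imide F5. Ring-closing metathesis with the second-generation Grubbs catalyst forms the C3=C4 bond and gives the dihydropyran imide F6, and LiOH/H2O2 removes the auxiliary to give 12.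

**Step 2.** The risks are insufficient facial or anti selectivity with this electron-rich aldehyde, and benzoyl transfer from the allylic to the benzylic oxygen under the basic conditions, which would scramble which oxygen later receives the glycolate.
Fallback, with a syn-selective allylboration followed by inversion at the allylic carbon; it sets out from 4 and returns at 7. Brown alkoxyallylboration of 4 with B-[(Z)-3-(methoxymethoxy)allyl]diisopinocampheylborane (from allyl methoxymethyl ether, s-BuLi, the appropriate antipode of B-methoxydiisopinocampheylborane and BF3·OEt2) gives the syn methoxymethyl ether alcohol F7, whose acetal cannot migrate. Rh2(OAc)4-catalysed insertion of 6 into its hydroxyl gives the glycolate ether F8. Me2BBr at −78 °C removes the acetal and gives the syn hydroxy ester F9. A Mitsunobu reaction with benzoic acid (PPh3, diisopropyl azodicarboxylate) inverts the allylic carbon and gives 7.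

**Step 10.** The risks are homocoupling of the benzylic halide during magnesium insertion, which would starve the addition of nucleophile, and base- or silica-mediated epimerisation at C6 of the liberated α-alkoxy ketone toward the more stable 2,6-cis ring.
Fallback, with a sulfone-stabilised benzylic carbanion in place of the Grignard reagent; it sets out from 16 and 17 and returns at 19. Chloride 17 and PhSO2Na in DMF give the benzylic phenyl sulfone F10. Its lithio derivative (n-BuLi, THF, −78 °C, 2 equiv) acylates on 16 to give the β-keto sulfone F11, which stays deprotonated on the sulfone side and so protects C6. Reductive desulfonylation with aluminium amalgam in aqueous THF gives 19.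

**Step 11.** The risk is poor facial selectivity if chelation between O1 and the carbonyl is incomplete, for instance when the ring adopts the conformer with the aryl group axial beside the hydride path.
Fallback, with the opposite epimer made on purpose and then inverted; it sets out from 19 and returns at 20. Reduction with LiBH(s-Bu)3 in THF at −78 °C follows the Felkin–Anh course and gives the (1'S) alcohol F12. A Mitsunobu reaction with 4-nitrobenzoic acid gives the inverted (1'R) 4-nitrobenzoate F13, and K2CO3 in MeOH releases 20.

## Further compounds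

F1 | step 5 | rac-1-[4-(benzyloxy)-3-methoxyphenyl]prop-2-en-1-ol | COc1cc(C(O)C=C)ccc1OCc1ccccc1
F2 | step 5 | (1S)-1-[4-(benzyloxy)-3-methoxyphenyl]prop-2-en-1-ol | COc1cc([C@@H](O)C=C)ccc1OCc1ccccc1
F3 | step 5 | 2-{[(1S)-1-[4-(benzyloxy)-3-methoxyphenyl]prop-2-en-1-yl]oxy}acetic acid | COc1cc([C@@H](OCC(=O)O)C=C)ccc1OCc1ccccc1
F4 | step 5 | (4R)-4-benzyl-3-(2-{[(1S)-1-[4-(benzyloxy)-3-methoxyphenyl]prop-2-en-1-yl]oxy}acetyl)-1,3-oxazolidin-2-one | COc1cc([C@@H](OCC(=O)N2[C@H](Cc3ccccc3)COC2=O)C=C)ccc1OCc1ccccc1
F5 | step 5 | (4R)-4-benzyl-3-[(2S)-2-{[(1S)-1-[4-(benzyloxy)-3-methoxyphenyl]prop-2-en-1-yl]oxy}pent-4-enoyl]-1,3-oxazolidin-2-one | COc1cc([C@@H](O[C@@H](CC=C)C(=O)N2[C@H](Cc3ccccc3)COC2=O)C=C)ccc1OCc1ccccc1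
F6 | step 5 | (4R)-4-benzyl-3-{[(2S,6S)-6-[4-(benzyloxy)-3-methoxyphenyl]-3,6-dihydro-2H-pyran-2-yl]carbonyl}-1,3-oxazolidin-2-one | COc1cc([C@@H]2C=CC[C@@H](C(=O)N3[C@H](Cc4ccccc4)COC3=O)O2)ccc1OCc1ccccc1
F7 | step 2 | (1R,2R)-1-[4-(benzyloxy)-3-methoxyphenyl]-2-(methoxymethoxy)but-3-en-1-ol | COc1cc([C@@H](O)[C@H](OCOC)C=C)ccc1OCc1ccccc1
F8 | step 2 | ethyl 2-{[(1R,2R)-1-[4-(benzyloxy)-3-methoxyphenyl]-2-(methoxymethoxy)but-3-en-1-yl]oxy}acetate | COc1cc([C@@H](OCC(=O)OCC)[C@H](OCOC)C=C)ccc1OCc1ccccc1
F9 | step 2 | ethyl 2-{[(1R,2R)-1-[4-(benzyloxy)-3-methoxyphenyl]-2-hydroxybut-3-en-1-yl]oxy}acetate | COc1cc([C@@H](OCC(=O)OCC)[C@H](O)C=C)ccc1OCc1ccccc1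
F10 | step 10 | 1-(benzyloxy)-4-[(phenylsulfonyl)methyl]benzene | O=S(=O)(Cc1ccc(OCc2ccccc2)cc1)c1ccccc1
F11 | step 10 | 1-[(2S,4R,6S)-6-[4-(benzyloxy)-3-methoxyphenyl]-4-[(tert-butyldimethylsilyl)oxy]oxan-2-yl]-2-[4-(benzyloxy)phenyl]-2-(phenylsulfonyl)ethan-1-one (both epimers at the sulfonyl carbon) | COc1cc([C@@H]2C[C@@H](O[Si](C)(C)C(C)(C)C)C[C@@H](C(=O)C(c3ccc(OCc4ccccc4)cc3)S(=O)(=O)c3ccccc3)O2)ccc1OCc1ccccc1
F12 | step 11 | (1S)-1-[(2S,4R,6S)-6-[4-(benzyloxy)-3-methoxyphenyl]-4-[(tert-butyldimethylsilyl)oxy]oxan-2-yl]-2-[4-(benzyloxy)phenyl]ethan-1-ol | COc1cc([C@@H]2C[C@@H](O[Si](C)(C)C(C)(C)C)C[C@@H]([C@@H](O)Cc3ccc(OCc4ccccc4)cc3)O2)ccc1OCc1ccccc1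
F13 | step 11 | (1R)-1-[(2S,4R,6S)-6-[4-(benzyloxy)-3-methoxyphenyl]-4-[(tert-butyldimethylsilyl)oxy]oxan-2-yl]-2-[4-(benzyloxy)phenyl]ethyl 4-nitrobenzoate | COc1cc([C@@H]2C[C@@H](O[Si](C)(C)C(C)(C)C)C[C@@H]([C@H](OC(=O)c5ccc([N+](=O)[O-])cc5)Cc3ccc(OCc4ccccc4)cc3)O2)ccc1OCc1ccccc1
A1 | alternative 1 | 5-[4-(benzyloxy)-3-methoxyphenyl]-3-(benzyloxy)-7-[4-(benzyloxy)benzyl]-6,8-dioxabicyclo[3.2.1]octane, ketal carbon bonded to O1 and the C1' oxygen, other centres as in the target | COc1cc([C@@]52C[C@@H](OCc6ccccc6)C[C@@H]([C@H](O5)Cc3ccc(OCc4ccccc4)cc3)O2)ccc1OCc1ccccc1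
A2 | alternative 1 | (3S,5S,6R)-3-(benzyloxy)-1-[4-(benzyloxy)-3-methoxyphenyl]-7-[4-(benzyloxy)phenyl]-5,6-dihydroxyheptan-1-one | COc1cc(C(=O)C[C@@H](OCc6ccccc6)C[C@H](O)[C@H](O)Cc3ccc(OCc4ccccc4)cc3)ccc1OCc1ccccc1
A3 | alternative 2 | (1R)-1-[(2S,4R,6S)-6-[4-(benzyloxy)-3-methoxyphenyl]-4-[(tert-butyldimethylsilyl)oxy]oxan-2-yl]-2-[4-(benzyloxy)phenyl]ethan-1-ol (identical with 20) | COc1cc([C@@H]2C[C@@H](O[Si](C)(C)C(C)(C)C)C[C@@H]([C@H](O)Cc3ccc(OCc4ccccc4)cc3)O2)ccc1OCc1ccccc1
A4 | alternative 2 | (1S,3R)-1-[4-(benzyloxy)-3-methoxyphenyl]-4-{(2R,3R)-3-[4-(benzyloxy)benzyl]oxiran-2-yl}-3-[(tert-butyldimethylsilyl)oxy]butan-1-ol | COc1cc([C@@H](O)C[C@@H](O[Si](C)(C)C(C)(C)C)C[C@H]2O[C@@H]2Cc3ccc(OCc4ccccc4)cc3)ccc1OCc1ccccc1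
A5 | alternative 3 | (2S)-2-[4-(benzyloxy)-3-methoxyphenyl]-2,3-dihydro-4H-pyran-4-one | COc1cc([C@@H]2CC(=O)C=CO2)ccc1OCc1ccccc1
A6 | alternative 3 | (E)-1-methoxy-3-[(trimethylsilyl)oxy]buta-1,3-diene | CO/C=C/C(=C)O[Si](C)(C)C
A7 | alternative 3 | (2S,6S)-2-[4-(benzyloxy)-3-methoxyphenyl]-6-ethenyloxan-4-one | COc1cc([C@@H]2CC(=O)C[C@@H](C=C)O2)ccc1OCc1ccccc1
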